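**Retrosynthetic overview**
- The target is the (3S,5S) anti-1,3-diol. It comes from a C3-O-carbamoyl, O-benzyl precursor by two deprotections.
- Key disconnection C3–C4: C3 acts as a configurationally defined α-oxygenated carbanion (d1, polarity-reversed carbinol carbon, a Hoppe α-lithio carbamate). C4 is the electrophilic CH2 of (S)-2-nonyloxirane. Both stereocentres are fixed in this one C–C bond formation, so no ketone reduction is needed.
- The carbamate comes from dihydroconiferyl alcohol (O-benzylation, O-carbamoylation). The oxirane comes from (S)-epichlorohydrin and n-octylmagnesium bromide.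
- Rings: none is built in the target (the arene is bought). The only ring made is the oxirane (step 1), which is opened again in the key step.

Assumption: (S)-epichlorohydrin, n-octylmagnesium bromide solution, dihydroconiferyl alcohol and (+)-sparteine are taken as commercially available catalogue items.

**Route**

Step 1
Reactants: 1 (S)-epichlorohydrin; 2 n-octylmagnesium bromide
Product: 4 (S)-2-nonyloxirane, via (S)-1-chloroundecan-2-ol 3 (not isolated)
Conditions: CuI (10 mol %), THF, −40 → −20 °C; then 2 M aq NaOH, n-Bu4NHSO4 (cat.), 0 °C → rt, same flask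
Reagents that add atoms: none
Why: CuI-catalysed Grignard opening (cuprate SN2) attacks the unsubstituted oxirane carbon of 1 without touching the stereocentre, and the chlorohydrin then closes by intramolecular Williamson displacement of chloride, so C5 of the target comes from the chiral pool with its (S) descriptor unchanged.

Step 2
Reactants: 5 dihydroconiferyl alcohol [4-(3-hydroxypropyl)-2-methoxyphenol]
Product: 6 3-[4-(benzyloxy)-3-methoxyphenyl]propan-1-ol
Conditions: BnBr (1.1 equiv), K2CO3 (1.5 equiv), acetone, reflux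
Reagents that add atoms: benzyl bromide, BrCc1ccccc1
Why: Williamson ether synthesis in which K2CO3 deprotonates only the phenol, so benzylation is chemoselective over the primary alcohol and gives an ether that tolerates s-BuLi at −78 °C, BF3·OEt2 and LiAlH4.

Step 3
Reactants: 6 3-[4-(benzyloxy)-3-methoxyphenyl]propan-1-ol
Product: 7 3-[4-(benzyloxy)-3-methoxyphenyl]propyl N,N-diisopropylcarbamate
Conditions: i-Pr2NCOCl (1.2 equiv), Et3N (1.5 equiv), CH2Cl2, reflux, 24 h
Reagents that add atoms: N,N-diisopropylcarbamoyl chloride, CC(C)N(C(C)C)C(Cl)=O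
Why: O-carbamoylation (acyl substitution) of the primary alcohol installs the Hoppe carbamate, the directing and dipole-stabilising group needed for α-lithiation.

Step 4
Reactants: 7 3-[4-(benzyloxy)-3-methoxyphenyl]propyl N,N-diisopropylcarbamate; 4 (S)-2-nonyloxirane
Product: 9 (3S,5S)-1-[4-(benzyloxy)-3-methoxyphenyl]-5-hydroxytetradecan-3-yl N,N-diisopropylcarbamate, via α-lithio carbamate 8 (not isolated)
Conditions: s-BuLi (1.3 equiv), (+)-sparteine (1.3 equiv), Et2O, −78 °C, 5 h; then 4 (1.5 equiv), BF3·OEt2 (1.5 equiv, added last), −78 °C, 3 h; H2O quench at −78 °C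
Reagents that add atoms: none
Why: Proposed new method: s-BuLi/(+)-sparteine removes the pro-R α-hydrogen of the O-alkyl carbamate under carbamate-directed control (Hoppe asymmetric deprotonation) to give the configurationally stable (R)-α-oxy organolithium 8, a d1 synthon, which opens BF3-activated oxirane 4 at its terminal CH2 by SN2 with retention at the carbanion, so C3 becomes (S) through the ligand while C5 is carried over untouched from 4; the closest known reaction types are Hoppe lithiation–electrophile trapping of alkyl carbamates and BF3·OEt2-promoted opening of terminal epoxides by organolithiums, including α-alkoxy organolithiums.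

Step 5
Reactants: 9 (3S,5S)-1-[4-(benzyloxy)-3-methoxyphenyl]-5-hydroxytetradecan-3-yl N,N-diisopropylcarbamate
Product: 10 (3S,5S)-1-[4-(benzyloxy)-3-methoxyphenyl]tetradecane-3,5-diol
Conditions: LiAlH4 (4 equiv), THF, reflux, 12 h; then H2O, 15% aq NaOH (Fieser work-up)
Reagents that add atoms: none
Why: Hydride reduction of the carbamate (attack at the carbamoyl C=O, helped by the neighbouring aluminium alkoxide) releases the C3 hydroxyl without breaking either stereogenic C–O bond and leaves the benzyl and methyl aryl ethers intact.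

Step 6
Reactants: 10 (3S,5S)-1-[4-(benzyloxy)-3-methoxyphenyl]tetradecane-3,5-diol
Product: 11 (3S,5S)-1-(4-hydroxy-3-methoxyphenyl)tetradecane-3,5-diol
Conditions: H2 (1 atm), 10% Pd/C, EtOAc–EtOH, rt
Reagents that add atoms: none
Why: Catalytic hydrogenolysis cleaves only the aryl benzyl ether, since no other benzylic C–O bond or reducible group is present, so both carbinol centres are unaffected.

The minor (3R,5S) syn diastereomer, which arises from imperfect enantioselection in step 4, is removed by chromatography at 9 or 10.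

**Compound list**
1 | (S)-epichlorohydrin | ClC[C@@H]1CO1 | starting material
2 | n-octylmagnesium bromide | CCCCCCCC[Mg]Br | starting material
3 | (S)-1-chloroundecan-2-ol | CCCCCCCCC[C@H](O)CCl | intermediate
4 | (S)-2-nonyloxirane | CCCCCCCCC[C@H]1CO1 | intermediate
5 | dihydroconiferyl alcohol, 4-(3-hydroxypropyl)-2-methoxyphenol | COc1cc(CCCO)ccc1O | starting material
6 | 3-[4-(benzyloxy)-3-methoxyphenyl]propan-1-ol | COc1cc(CCCO)ccc1OCc1ccccc1 | intermediate
7 | 3-[4-(benzyloxy)-3-methoxyphenyl]propyl N,N-diisopropylcarbamate | COc1cc(CCCOC(=O)N(C(C)C)C(C)C)ccc1OCc1ccccc1 | intermediate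
8 | (R)-1-lithio-3-[4-(benzyloxy)-3-methoxyphenyl]propyl N,N-diisopropylcarbamate, formed as its (+)-sparteine complex (ligand not drawn) | [Li][C@@H](OC(=O)N(C(C)C)C(C)C)CCc1ccc(OCc2ccccc2)c(OC)c1 | intermediate
9 | (3S,5S)-1-[4-(benzyloxy)-3-methoxyphenyl]-5-hydroxytetradecan-3-yl N,N-diisopropylcarbamate | CCCCCCCCC[C@H](O)C[C@@H](OC(=O)N(C(C)C)C(C)C)CCc1ccc(OCc2ccccc2)c(OC)c1 | intermediate
10 | (3S,5S)-1-[4-(benzyloxy)-3-methoxyphenyl]tetradecane-3,5-diol | CCCCCCCCC[C@H](O)C[C@@H](O)CCc1ccc(OCc2ccccc2)c(OC)c1 | intermediate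
11 | (3S,5S)-1-(4-hydroxy-3-methoxyphenyl)tetradecane-3,5-diol | CCCCCCCCC[C@H](O)C[C@@H](O)CCc1ccc(O)c(OC)c1 | target

**Step count**
Total: 6 steps. Longest linear sequence: 5 steps (5 → 6 → 7 → 9 → 10 → 11); the oxirane branch is 1 step.

**Steps most likely to fail, with fallbacks**

Step 4 (highest risk). The intermolecular, BF3-promoted epoxide opening by a sparteine-bound α-lithio carbamate is unproven. BF3 may destroy 8, s-BuLi may attack the benzylic ether CH2, and the dr may erode. The fallback keeps the C3–C4 bond and oxirane 4 but changes the d1 partner to an acyl-anion equivalent. It sets out from 6 and comes back at 10. Oxidise 6 (Dess–Martin periodinane, CH2Cl2) to 3-[4-(benzyloxy)-3-methoxyphenyl]propanal F1. Thioacetalise it (propane-1,3-dithiol, BF3·OEt2) to 2-{2-[4-(benzyloxy)-3-methoxyphenyl]ethyl}-1,3-dithiane F2. Deprotonate (n-BuLi, THF, −30 °C) to the 2-lithio-1,3-dithiane F3 and add 4 (Corey–Seebach alkylation) to give the (S)-β-hydroxy dithiane F4. Unmask with I2, NaHCO3 in aqueous acetone to (5S)-1-[4-(benzyloxy)-3-methoxyphenyl]-5-hydroxytetradecan-3-one F5. Reduce with Me4NBH(OAc)3 (MeCN/AcOH, −30 °C; Evans–Saksena intramolecular hydride delivery, 1,3-anti) to reach 10.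

Step 5. A hindered secondary N,N-diisopropylcarbamate can resist LiAlH4, or can migrate to the C5 oxygen and cleave slowly. The fallback replaces the activating group by Hoppe's acid/base-cleavable oxazolidine carbamate. It sets out from 6 and comes back at 10. Acylate 6 with 2,2,4,4-tetramethyl-1,3-oxazolidine-3-carbonyl chloride (NaH, THF) to 3-[4-(benzyloxy)-3-methoxyphenyl]propyl 2,2,4,4-tetramethyl-1,3-oxazolidine-3-carboxylate F6. Lithiate as in step 4 to the α-lithio oxazolidine carbamate F7 and open 4 to the (3S,5S)-hydroxy oxazolidine carbamate F8. MeSO3H in refluxing MeOH opens the N,O-acetal to the N-(1-hydroxy-2-methylpropan-2-yl)carbamate F9. Ba(OH)2·8H2O in refluxing MeOH then releases 10 by intramolecular acyl transfer.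

Step 1. Halide scrambling or direct chloride displacement on epichlorohydrin would lower the ee of 4, and that would show up as the syn diastereomer later. The fallback sets the oxirane stereocentre by kinetic resolution instead of the chiral pool. It sets out from 2 and comes back at 4. Couple 2 with allyl bromide (CuI cat., THF) to undec-1-ene F10, which is also an inexpensive article of commerce. Epoxidise with mCPBA (CH2Cl2) to racemic 2-nonyloxirane F11. Resolve by Jacobsen hydrolytic kinetic resolution (0.55 equiv H2O, 0.5 mol % [N,N'-bis(3,5-di-tert-butylsalicylidene)-1,2-cyclohexanediaminato]cobalt acetate, trivalent cobalt, ligand enantiomer chosen so that the (R)-oxirane is hydrolysed). Distil the unreacted (S)-oxirane 4 from the diol.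

**Further compounds**
F1 | step 4 | 3-[4-(benzyloxy)-3-methoxyphenyl]propanal | COc1cc(CCC=O)ccc1OCc1ccccc1
F2 | step 4 | 2-{2-[4-(benzyloxy)-3-methoxyphenyl]ethyl}-1,3-dithiane | COc1cc(CCC2SCCCS2)ccc1OCc1ccccc1
F3 | step 4 | 2-lithio-2-{2-[4-(benzyloxy)-3-methoxyphenyl]ethyl}-1,3-dithiane | COc1cc(CCC2([Li])SCCCS2)ccc1OCc1ccccc1
F4 | step 4 | (2S)-1-{2-[2-(4-(benzyloxy)-3-methoxyphenyl)ethyl]-1,3-dithian-2-yl}undecan-2-ol | CCCCCCCCC[C@H](O)CC1(CCc2ccc(OCc3ccccc3)c(OC)c2)SCCCS1
F5 | step 4 | (5S)-1-[4-(benzyloxy)-3-methoxyphenyl]-5-hydroxytetradecan-3-one | CCCCCCCCC[C@H](O)CC(=O)CCc1ccc(OCc2ccccc2)c(OC)c1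
F6 | step 5 | 3-[4-(benzyloxy)-3-methoxyphenyl]propyl 2,2,4,4-tetramethyl-1,3-oxazolidine-3-carboxylate | COc1cc(CCCOC(=O)N2C(C)(C)OCC2(C)C)ccc1OCc1ccccc1
F7 | step 5 | (R)-1-lithio-3-[4-(benzyloxy)-3-methoxyphenyl]propyl 2,2,4,4-tetramethyl-1,3-oxazolidine-3-carboxylate | [Li][C@@H](OC(=O)N1C(C)(C)OCC1(C)C)CCc2ccc(OCc3ccccc3)c(OC)c2
F8 | step 5 | (3S,5S)-1-[4-(benzyloxy)-3-methoxyphenyl]-5-hydroxytetradecan-3-yl 2,2,4,4-tetramethyl-1,3-oxazolidine-3-carboxylate | CCCCCCCCC[C@H](O)C[C@@H](OC(=O)N1C(C)(C)OCC1(C)C)CCc2ccc(OCc3ccccc3)c(OC)c2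
F9 | step 5 | (3S,5S)-1-[4-(benzyloxy)-3-methoxyphenyl]-5-hydroxytetradecan-3-yl N-(1-hydroxy-2-methylpropan-2-yl)carbamate | CCCCCCCCC[C@H](O)C[C@@H](OC(=O)NC(C)(C)CO)CCc1ccc(OCc2ccccc2)c(OC)c1
F10 | step 1 | undec-1-ene | C=CCCCCCCCCC
F11 | step 1 | racemic 2-nonyloxirane | CCCCCCCCCC1CO1
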